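**Plan**

Numbering: the lactone is O1, C2 (quaternary), C3, C4, C5 (C=O), and Cα is the side-chain CH. The carboxyl carbon on Cα and the lactone carbonyl C5 lie at the two ends of the run Cα–C2–C3–C4. Both are at the acid oxidation level, so joining them as one C=C turns the open stereodiad into a cyclohex-3-ene whose ring carbons 1 and 2 are C2 and Cα.
Cuts, in retrosynthetic order: the malate C1 acyl–O(decyl) bond; the lactone O1–C5 bond; the two carboxyl carbons rejoined as the ring alkene; Cα–C2 and C3–C4 together by retro-[4+2]; the decyl–diene C–C bond (sulfolene alkylation).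
Forward: the C10 chain is joined to 3-sulfolene and released as the E-diene. The only carbocycle, a temporary cyclohexene, closes in the cycloaddition and is opened again by ozonolysis. The γ-lactone closes on acidification after debenzoylation, and the malate ester is attached last.
Stereochemistry: Cα and C2 arise together in the cycloaddition. Their relative configuration comes from the E-diene plus formyl-endo topology, and their absolute configuration from a chiral N-protonated oxazaborolidine. The carbinol centre is carried over unchanged from D-malic acid.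

Key step: step 7

Assumption: the sense of induction in step 7 is taken from the accepted formyl C–H···O binding model for 2-substituted acroleins on this catalyst. Both precatalyst enantiomers are commercial, so the (3aR) form would replace the (3aS) form if a correlation at the hydroxy lactone diacid stage showed the opposite sense.

**Step 1**
Reactants: 1 10-bromodecan-1-ol
Product: 2 [(10-bromodecyl)oxy](tert-butyl)diphenylsilane
Conditions: t-BuPh2SiCl (1.1 equiv), imidazole (2 equiv), CH2Cl2, 0 °C → rt
Reagents that add atoms: tert-butyl(chloro)diphenylsilane, CC(C)(C)[Si](Cl)(c1ccccc1)c1ccccc1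
Why: Imidazole-promoted silylation of a primary alcohol gives a TBDPS ether that should tolerate the strong base, heat, cationic Lewis acid and oxidants of steps 3–8, and no stereocentre is involved.

**Step 2**
Reactants: 2 [(10-bromodecyl)oxy](tert-butyl)diphenylsilane
Product: 3 tert-butyl[(10-iododecyl)oxy]diphenylsilane
Conditions: NaI (3 equiv), acetone, reflux
Reagents that add atoms: sodium iodide, [Na+].[I-]
Why: Finkelstein halide exchange (SN2), driven by precipitation of NaBr, supplies an iodide reactive enough to trap the short-lived sulfolene anion at −78 °C.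

**Step 3**
Reactants: 3 tert-butyl[(10-iododecyl)oxy]diphenylsilane; 4 3-sulfolene (2,5-dihydrothiophene 1,1-dioxide)
Product: 6 rac-2-{10-[(tert-butyldiphenylsilyl)oxy]decyl}-2,5-dihydrothiophene 1,1-dioxide, via 2-lithio-3-sulfolene 5 (not isolated)
Conditions: 4 (2 equiv) premixed with 3, LiN(SiMe3)2 (2 equiv) added last, THF/HMPA (5:1), −78 °C
Reagents that add atoms: none
Why: In this α-sulfonyl carbanion alkylation the allylic anion is generated in the presence of the primary iodide, so that SN2 capture at C2 outruns its ring opening to the butadienesulfinate; the new centre is racemic and vanishes in step 4.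

**Step 4**
Reactants: 6 rac-2-{10-[(tert-butyldiphenylsilyl)oxy]decyl}-2,5-dihydrothiophene 1,1-dioxide
Product: 7 tert-butyl[(11E)-tetradeca-11,13-dien-1-yloxy]diphenylsilane
Conditions: PhMe, 110 °C, slow N2 stream, trace 2,6-di-tert-butyl-4-methylphenol
Reagents that add atoms: none
Why: Cheletropic extrusion of SO2 is concerted and disrotatory and turns the single C2 substituent outward, so the 1-alkylbutadiene should form as the E isomer only.

**Step 5**
Reactants: 8 2,2-dimethyl-1,3-dioxan-5-one
Product: 10 2,2-dimethyl-4H-1,3-dioxin-5-yl benzoate, via potassium enolate 9 (not isolated)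
Conditions: KN(SiMe3)2 (1.05 equiv), THF, −78 °C (ketone added to base); then PhCOCl (1.1 equiv), −78 → 0 °C
Reagents that add atoms: benzoyl chloride, O=C(Cl)c1ccccc1
Why: O-acylation of the weakly ion-paired potassium enolate by the hard acid chloride gives the enol ester, which is the 4H-1,3-dioxin needed for step 6.

**Step 6**
Reactants: 10 2,2-dimethyl-4H-1,3-dioxin-5-yl benzoate
Product: 11 2-(benzoyloxy)acrolein (3-oxoprop-1-en-2-yl benzoate)
Conditions: PhMe, 110 °C, acetone distilled off, trace 2,6-di-tert-butyl-4-methylphenol; stored cold and used promptly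
Reagents that add atoms: none
Why: A thermal retro-hetero-Diels–Alder reaction splits the 4H-1,3-dioxin into acetone and the 1-oxadiene, which is the 2-acyloxyacrolein, and removing acetone makes the cleavage irreversible.

**Step 7**
Reactants: 7 tert-butyl[(11E)-tetradeca-11,13-dien-1-yloxy]diphenylsilane; 11 2-(benzoyloxy)acrolein
Product: 12 (1R,2R)-1-formyl-2-{10-[(tert-butyldiphenylsilyl)oxy]decyl}cyclohex-3-en-1-yl benzoate
Conditions: 11 (1.5 equiv), (3aS)-1-(2-methylphenyl)-3,3-diphenyltetrahydro-1H,3H-pyrrolo[1,2-c][1,3,2]oxazaborole (C24H24BNO, 20 mol %) + HN(SO2CF3)2 (18 mol %), CH2Cl2, −78 → −40 °C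
Reagents that add atoms: none
Why: The N-protonated oxazaborolidine binds the formyl oxygen of s-trans 11 (supported by a formyl C–H···O contact to the ring oxygen), lowers its LUMO and sets off a concerted, asynchronous [4+2] cycloaddition in which the C3–C4 bond (diene CH2 terminus to acrolein CH2) forms ahead of the Cα–C2 bond (alkyl-bearing terminus to the oxygenated carbon). The closest known reaction type is the catalytic enantioselective Diels–Alder reaction of 2-substituted acroleins (2-bromo, 2-methyl, 2-acyloxy) with cyclic and acyclic dienes under chiral cationic boron or ammonium catalysis, and the present diene–dienophile pair is a new combination within that class. The one ring formed, the temporary cyclohexene, closes by intermolecular suprafacial–suprafacial union of the four diene carbons with the C=C of 11. C2 of the target (C1 of 12, R) is set by the catalyst, whose convex-face phenyl group covers the Si face of the oxygen-bearing carbon so that the diene adds to the Re face, and Cα (C2 of 12, R) is set relative to it by the E geometry of 7 together with the formyl-endo transition state, which places the chain cis to CHO and trans to OBz. The step needs 1,2 regiochemistry, endo topology and one dienophile face: the regiochemistry is secured by the matched coefficients of a 1-alkyl diene (largest HOMO lobe at the free terminus) and a captodative acrolein (largest LUMO lobe at CH2), and the endo preference by secondary overlap with the cationic formyl group in a diene that has neither a bridging CH2 nor a C2 substituent to push the aldehyde outward, helped by the bulky benzoate, which fits better in the open exo sector. The aldehyde sits on a quaternary carbon and cannot enolise, so the adduct should not epimerise on isolation.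

**Step 8**
Reactants: 12 (1R,2R)-1-formyl-2-{10-[(tert-butyldiphenylsilyl)oxy]decyl}cyclohex-3-en-1-yl benzoate
Product: 15 (2S,3R)-3-(benzoyloxy)-3-carboxy-2-{10-[(tert-butyldiphenylsilyl)oxy]decyl}hexanedioic acid, via secondary ozonide 13 (not isolated), via trialdehyde 14 (not isolated)
Conditions: O3, CH2Cl2, −78 °C; PPh3 (1.05 equiv), −78 → 0 °C; then NaClO2 (6 equiv), NaH2PO4, 2-methyl-2-butene, t-BuOH/THF/H2O, 0 °C → rt; no amine and no basic wash before the oxidation is complete
Reagents that add atoms: ozone, [O-][O+]=O; sodium chlorite, [Na+].[O-]Cl=O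
Why: Criegee ozonolysis of the only alkene, neutral phosphine reduction and a buffered Pinnick oxidation raise all three formyl groups to carboxyl groups in one pot; the weakly acidic buffer should keep the transient Cα-formyl compound from epimerising or losing benzoate, and peracid work-ups are avoided because they invite Baeyer–Villiger loss of the tertiary formyl carbon.

**Step 9**
Reactants: 15 (2S,3R)-3-(benzoyloxy)-3-carboxy-2-{10-[(tert-butyldiphenylsilyl)oxy]decyl}hexanedioic acid
Product: 17 (2R)-2-[(1S)-1-carboxy-11-hydroxyundecyl]-5-oxooxolane-2-carboxylic acid, via trisodium seco-tricarboxylate 16 (not isolated)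
Conditions: 5 M aq NaOH/EtOH, 50 °C; EtOH evaporated, Et2O wash; 3 M HCl to pH ≤ 1, 60 °C; EtOAc extraction
Reagents that add atoms: none
Why: Saponification of the α-carboxy-activated tertiary benzoate and hydroxide cleavage of the TBDPS ether (a classical removal for this group) proceed in one alkaline medium in which the carboxylates block enolisation at Cα, and acidification then closes the five-membered lactone by attack of the C2 hydroxyl on C5 without breaking any bond to a stereocentre.

**Step 10**
Reactants: 18 D-malic acid ((R)-2-hydroxybutanedioic acid)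
Product: 19 (3R)-2,5-dioxooxolan-3-yl trifluoroacetate
Conditions: (CF3CO)2O (3 equiv, neat), 0 °C → rt; volatiles removed in vacuo; used crude
Reagents that add atoms: trifluoroacetic anhydride, O=C(OC(=O)C(F)(F)F)C(F)(F)F
Why: Trifluoroacetic anhydride acylates the hydroxyl and cyclodehydrates the 1,4-diacid through a mixed anhydride, and the C–O bond at the stereocentre is never broken, so the R configuration is retained.

**Step 11**
Reactants: 17 (2R)-2-[(1S)-1-carboxy-11-hydroxyundecyl]-5-oxooxolane-2-carboxylic acid; 19 (3R)-2,5-dioxooxolan-3-yl trifluoroacetate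
Product: 21 (2R)-2-[(1S)-1-carboxy-11-{[(2R)-3-carboxy-2-hydroxypropanoyl]oxy}undecyl]-5-oxooxolane-2-carboxylic acid (CNP0457473.1), via O-trifluoroacetyl ester 20 (not isolated)
Conditions: 19 (3 equiv), THF, rt, no base; then H2O/THF (1:1), rt; reversed-phase chromatography
Reagents that add atoms: none
Why: In this regioselective alcoholysis of an unsymmetrical cyclic anhydride the primary alcohol, the only hydroxyl of 17, opens 19 at the carbonyl next to the electron-poor trifluoroacetoxy carbon to give the 1-ester, carboxyl groups are acylated only reversibly without base, and water then solvolyses the labile trifluoroacetate and any mixed anhydride without touching the lactone, the malate ester or any stereocentre.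

**Compound list**

1 | 10-bromodecan-1-ol | OCCCCCCCCCCBr | starting material
2 | [(10-bromodecyl)oxy](tert-butyl)diphenylsilane | BrCCCCCCCCCCO[Si](c1ccccc1)(c1ccccc1)C(C)(C)C | intermediate
3 | tert-butyl[(10-iododecyl)oxy]diphenylsilane | ICCCCCCCCCCO[Si](c1ccccc1)(c1ccccc1)C(C)(C)C | intermediate
4 | 3-sulfolene | O=S1(=O)CC=CC1 | starting material
5 | 2-lithio-3-sulfolene (not isolated) | [Li]C1C=CCS1(=O)=O | intermediate
6 | rac-2-{10-[(tert-butyldiphenylsilyl)oxy]decyl}-2,5-dihydrothiophene 1,1-dioxide | O=S1(=O)CC=CC1CCCCCCCCCCO[Si](c1ccccc1)(c1ccccc1)C(C)(C)C | intermediate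
7 | tert-butyl[(11E)-tetradeca-11,13-dien-1-yloxy]diphenylsilane | C=C/C=C/CCCCCCCCCCO[Si](c1ccccc1)(c1ccccc1)C(C)(C)C | intermediate
8 | 2,2-dimethyl-1,3-dioxan-5-one | CC1(C)OCC(=O)CO1 | starting material
9 | potassium 2,2-dimethyl-4H-1,3-dioxin-5-olate (not isolated) | CC1(C)OCC([O-])=CO1.[K+] | intermediate
10 | 2,2-dimethyl-4H-1,3-dioxin-5-yl benzoate | CC1(C)OCC(OC(=O)c2ccccc2)=CO1 | intermediate
11 | 2-(benzoyloxy)acrolein | C=C(C=O)OC(=O)c1ccccc1 | intermediate
12 | (1R,2R)-1-formyl-2-{10-[(tert-butyldiphenylsilyl)oxy]decyl}cyclohex-3-en-1-yl benzoate (chain cis to CHO) | O=C[C@@]1(OC(=O)c2ccccc2)CCC=C[C@H]1CCCCCCCCCCO[Si](c1ccccc1)(c1ccccc1)C(C)(C)C | intermediate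
13 | secondary ozonide of 12, a 7,8,9-trioxabicyclo[4.2.1]nonane, bridge orientation undefined (not isolated) | O=C[C@@]1(OC(=O)c2ccccc2)CCC2OOC(O2)[C@H]1CCCCCCCCCCO[Si](c1ccccc1)(c1ccccc1)C(C)(C)C | intermediate
14 | (2S,3R)-3-formyl-1,6-dioxo-2-{10-[(tert-butyldiphenylsilyl)oxy]decyl}hexan-3-yl benzoate (not isolated) | O=C[C@@](OC(=O)c1ccccc1)(CCC=O)[C@@H](C=O)CCCCCCCCCCO[Si](c1ccccc1)(c1ccccc1)C(C)(C)C | intermediate
15 | (2S,3R)-3-(benzoyloxy)-3-carboxy-2-{10-[(tert-butyldiphenylsilyl)oxy]decyl}hexanedioic acid | OC(=O)[C@@](OC(=O)c1ccccc1)(CCC(=O)O)[C@@H](C(=O)O)CCCCCCCCCCO[Si](c1ccccc1)(c1ccccc1)C(C)(C)C | intermediate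
16 | trisodium (2S,3R)-3-carboxylato-3-hydroxy-2-(10-hydroxydecyl)hexanedioate (not isolated) | [Na+].[Na+].[Na+].[O-]C(=O)[C@@](O)(CCC(=O)[O-])[C@@H](C(=O)[O-])CCCCCCCCCCO | intermediate
17 | (2R)-2-[(1S)-1-carboxy-11-hydroxyundecyl]-5-oxooxolane-2-carboxylic acid | OCCCCCCCCCC[C@H](C(=O)O)[C@@]1(C(=O)O)CCC(=O)O1 | intermediate
18 | D-malic acid | O=C(O)C[C@@H](O)C(=O)O | starting material
19 | (3R)-2,5-dioxooxolan-3-yl trifluoroacetate | O=C1C[C@@H](OC(=O)C(F)(F)F)C(=O)O1 | intermediate
20 | O-trifluoroacetyl derivative of 21 (not isolated) | O=C(O)C[C@@H](OC(=O)C(F)(F)F)C(=O)OCCCCCCCCCC[C@H](C(=O)O)[C@@]1(C(=O)O)CCC(=O)O1 | intermediate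
21 | (2R)-2-[(1S)-1-carboxy-11-{[(2R)-3-carboxy-2-hydroxypropanoyl]oxy}undecyl]-5-oxooxolane-2-carboxylic acid | O=C(O)C[C@@H](O)C(=O)OCCCCCCCCCC[C@H](C(=O)O)[C@@]1(C(=O)O)CCC(=O)O1 | target

**Step count**

Total steps: 11. Longest linear sequence: 8 (steps 1, 2, 3, 4, 7, 8, 9, 11).

**Steps most likely to fail**

**Step 7.** The formyl-endo preference or the facial discrimination may be insufficient with a flexible 1-alkyl acyclic diene, and slow turnover may let the dienophile polymerise.
- The fallback keeps the same two ring-forming bonds but separates the quaternary centre from the endo/exo question. It sets out from 7.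
- Cycloaddition of 7 with 2,2,2-trifluoroethyl acrylate is run under the same catalyst family. The enantiomer is the one assigned by the α-C–H···O binding model for acrylates, expected to be the (3aR) form. Endo selectivity is reliably high for this pairing of an unsubstituted acrylate with a 1-substituted diene.
- This should give 2,2,2-trifluoroethyl (1S,2R)-2-{10-[(tert-butyldiphenylsilyl)oxy]decyl}cyclohex-3-ene-1-carboxylate F1.
- Deprotonation with KN(SiMe3)2 (THF, −78 °C) erases the carboxyl-bearing centre. 3-Phenyl-2-(phenylsulfonyl)oxaziridine then delivers oxygen to the enolate face anti to the neighbouring chain, giving 2,2,2-trifluoroethyl (1R,2R)-1-hydroxy-2-{10-[(tert-butyldiphenylsilyl)oxy]decyl}cyclohex-3-ene-1-carboxylate F2.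
- Cleavage of the ring alkene with RuCl3 (cat.)/NaIO4 in MeCN/EtOAc/H2O, followed by lactonisation on acidic work-up, leads to (2S)-2-[(2R)-5-oxo-2-(2,2,2-trifluoroethoxycarbonyl)oxolan-2-yl]-12-[(tert-butyldiphenylsilyl)oxy]dodecanoic acid F3.
- The conditions of step 9 hydrolyse the ester and the silyl ether and re-close the lactone, so the route is rejoined at 17.

**Step 8.** Benzoate may be lost by β-elimination, or Cα may epimerise, during the period in which Cα carries a formyl group.
- The fallback removes the leaving group before the ring is opened. It sets out from 12.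
- Pinnick oxidation of the formyl group alone gives (1R,2R)-1-(benzoyloxy)-2-{10-[(tert-butyldiphenylsilyl)oxy]decyl}cyclohex-3-ene-1-carboxylic acid F4.
- LiOH in aqueous THF/MeOH removes the benzoate and leaves the silyl ether in place, giving (1R,2R)-1-hydroxy-2-{10-[(tert-butyldiphenylsilyl)oxy]decyl}cyclohex-3-ene-1-carboxylic acid F5.
- Ozonolysis (O3, then Me2S) now gives an aldehyde whose β-oxygen is a poor leaving group, because the tertiary hydroxyl traps C5 as a lactol. The product is (2R)-5-hydroxy-2-{(2S)-1-oxo-12-[(tert-butyldiphenylsilyl)oxy]dodecan-2-yl}oxolane-2-carboxylic acid F6.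
- PhI(OAc)2 with catalytic 2,2,6,6-tetramethylpiperidine-1-oxyl in aqueous MeCN oxidises the lactol and the formyl group together to (2R)-2-{(1S)-1-carboxy-11-[(tert-butyldiphenylsilyl)oxy]undecyl}-5-oxooxolane-2-carboxylic acid F7.
- The alkaline desilylation and acid re-lactonisation of step 9 bring the material back to 17.

**Step 11.** Acyl exchange between 19 and the two free carboxyl groups may lead to self-esterification, and trifluoroacetyl transfer to the alcohol may lower conversion.
- The fallback masks the core acids first. It sets out from 17.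
- O-tert-butyl-N,N'-diisopropylisourea (CH2Cl2, rt) esterifies only the carboxyl groups, giving tert-butyl (2R)-2-[(2S)-1-tert-butoxy-12-hydroxy-1-oxododecan-2-yl]-5-oxooxolane-2-carboxylate F8.
- Opening of 19 by this alcohol under the conditions of step 11 gives the O-trifluoroacetyl malate half-ester of the di-tert-butyl ester F9.
- CF3CO2H/CH2Cl2 removes both tert-butyl groups and returns to 20, which water converts into 21 as in the main route.

**Further compounds**

F1 | step 7 | 2,2,2-trifluoroethyl (1S,2R)-2-{10-[(tert-butyldiphenylsilyl)oxy]decyl}cyclohex-3-ene-1-carboxylate | O=C(OCC(F)(F)F)[C@H]1CCC=C[C@H]1CCCCCCCCCCO[Si](c1ccccc1)(c1ccccc1)C(C)(C)C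
F2 | step 7 | 2,2,2-trifluoroethyl (1R,2R)-1-hydroxy-2-{10-[(tert-butyldiphenylsilyl)oxy]decyl}cyclohex-3-ene-1-carboxylate | O=C(OCC(F)(F)F)[C@@]1(O)CCC=C[C@H]1CCCCCCCCCCO[Si](c1ccccc1)(c1ccccc1)C(C)(C)C
F3 | step 7 | (2S)-2-[(2R)-5-oxo-2-(2,2,2-trifluoroethoxycarbonyl)oxolan-2-yl]-12-[(tert-butyldiphenylsilyl)oxy]dodecanoic acid | CC(C)(C)[Si](c1ccccc1)(c1ccccc1)OCCCCCCCCCC[C@H](C(=O)O)[C@@]1(C(=O)OCC(F)(F)F)CCC(=O)O1
F4 | step 8 | (1R,2R)-1-(benzoyloxy)-2-{10-[(tert-butyldiphenylsilyl)oxy]decyl}cyclohex-3-ene-1-carboxylic acid | OC(=O)[C@@]1(OC(=O)c2ccccc2)CCC=C[C@H]1CCCCCCCCCCO[Si](c1ccccc1)(c1ccccc1)C(C)(C)C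
F5 | step 8 | (1R,2R)-1-hydroxy-2-{10-[(tert-butyldiphenylsilyl)oxy]decyl}cyclohex-3-ene-1-carboxylic acid | OC(=O)[C@@]1(O)CCC=C[C@H]1CCCCCCCCCCO[Si](c1ccccc1)(c1ccccc1)C(C)(C)C
F6 | step 8 | (2R)-5-hydroxy-2-{(2S)-1-oxo-12-[(tert-butyldiphenylsilyl)oxy]dodecan-2-yl}oxolane-2-carboxylic acid (lactol, anomeric mixture) | CC(C)(C)[Si](c1ccccc1)(c1ccccc1)OCCCCCCCCCC[C@H](C=O)[C@@]1(C(=O)O)CCC(O)O1
F7 | step 8 | (2R)-2-{(1S)-1-carboxy-11-[(tert-butyldiphenylsilyl)oxy]undecyl}-5-oxooxolane-2-carboxylic acid | CC(C)(C)[Si](c1ccccc1)(c1ccccc1)OCCCCCCCCCC[C@H](C(=O)O)[C@@]1(C(=O)O)CCC(=O)O1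
F8 | step 11 | tert-butyl (2R)-2-[(2S)-1-tert-butoxy-12-hydroxy-1-oxododecan-2-yl]-5-oxooxolane-2-carboxylate | OCCCCCCCCCC[C@H](C(=O)OC(C)(C)C)[C@@]1(C(=O)OC(C)(C)C)CCC(=O)O1
F9 | step 11 | O-trifluoroacetyl malate half-ester of the di-tert-butyl ester | O=C(O)C[C@@H](OC(=O)C(F)(F)F)C(=O)OCCCCCCCCCC[C@H](C(=O)OC(C)(C)C)[C@@]1(C(=O)OC(C)(C)C)CCC(=O)O1
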